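**Remarks.** Atoms carry the labels defined in the analysis, always with the element letter (C9a, N4); bare numbers are compounds. The same atom labels are used for the corresponding atoms of every intermediate. Compounds 7–11 are named with indene locants: indene C1 = C10, C2 = C11, C3 = C12, C3a = C9a, C4 = C5, C5 = C6, C6 = C7, C7 = C8, C7a = C9; the three arm carbons on C3a are C1–C3.

## Analysis of the target

Target 26 is pentacyclic. A pyrrolidine (ring A: N4, C1, C2, C3, C9a) and an azepane (ring B: N4, C5–C8, C9, C9a) share the N4–C9a bond. A cyclopentane (ring C: C9, C9a, C12, C11, C10) is fused to ring B along C9–C9a and meets ring A only at C9a. A γ-lactone (ring D: C11, O, C14, C13, C12) is cis-fused to ring C, and a second γ-lactone (ring E: C18, C19, C20, C21, O) hangs on C3. There are nine stereocentres: C3, C9, C9a, C10, C11, C12, C13, C18 and C20.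

On ring C the ethyl group (on C10), the lactone oxygen (on C11), C13 (on C12), C1 (on C9a) and H9 lie on one face; N4 and C8 lie on the other, so rings B and C are cis-fused. At C13 the methyl group (C17) is exo and the hydroxyl endo to the C/D bicycle. Across ring A the C3 substituent is cis to C9, C3/C18 are threo, and the C20 methyl is cis to the C18 substituent.

The sensitive groups are the two γ-lactones (nucleophiles, hydride, base), the epimerisable C20, the tertiary α-hydroxy lactone and the oxidisable tertiary amine. The synthesis is hard because C9a is a fully substituted carbon that is bonded to nitrogen, shared by three rings and flanked by the stereocentres C9 and C12; seven of the nine stereocentres sit on one compact core.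

The strategy rests on the N4–C9a bond. If N4 is taken out from between C9a and C5, rings B and C become a cis-hydrindanone in which C9a is an all-carbon quaternary centre α to a ketone (C5) and carries the three-carbon arm C1–C3. Aldol and hydrogenation chemistry can control such a centre, and nitrogen can be inserted afterwards with retention.

## Retrosynthetic reasoning

**26 ⇒ 25 (O–Si).** The tertiary hydroxyl on C13 is carried as a silyl ether from 17 onwards. It must be masked for the enolate methylation. It must also not trap the N-acyliminium ion or react with the thionating agent. Its bulk sits on the C12 side of ring A and is used for facial control at C3. Cleavage is left to the end because it is mild to both lactones and to C20.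

**25 ⇒ 24 ⇒ 23 (C5 carbonyl).** The lactam carbonyl is kept as long as possible. It makes N4 non-basic and it is what allows the oxidation at C3 and the N-acyliminium addition. It is removed through thiolactam 24 so that the two lactone carbonyls are not touched.

**23 ⇒ 22 ⇒ 19 + 21 (C3–C18).** This is the only bond that joins ring E to the core, and C3 is α to the amide nitrogen. Cutting it gives the latent N-acyliminium ion 19 and the silyloxyfuran 21, a γ-nucleophilic butenolide equivalent made from 20. The forward addition must set C3 (face of ring A) and C18 (threo); hydrogenation of butenolide 22 then sets C20.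

**19 ⇒ 18 (C3–O).** Oxidation at the carbon next to nitrogen needs no regiocontrol: C9a has no hydrogen and C5 is the carbonyl, so only C3 can react.

**18 ⇒ 17 ⇒ 16 (C13–C17 and O–Si).** The methyl group is put on last in ring D, on a planar enolate. Both C13 epimers of 16 and 17 therefore converge, and the exo face of the cis-fused C/D bicycle decides the configuration.

**16 ⇒ 14 ⇒ 12 + 13 (lactone C–O and C12–C13).** In 12, C11 is a ketone and C12 its less substituted α-carbon. An aldol addition to the two-carbon aldehyde ester 13 brings in C13 with its oxygen and C14 in one step. Reduction of C11 from the face opposite to its two neighbours, followed by lactonisation, closes ring D.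

**12 ⇒ 11 (N4–C9a and N4–C5; the key disconnection).** Removing N4 from ring B leaves the cis-hydrindanedione 11 with an azide at the end of the C1–C3 arm. Forward, the azide nitrogen has to add to the C5 carbonyl and C9a has to migrate to nitrogen. This forms both N–C bonds, closes ring A and enlarges the cyclohexanone to the ring B lactam without touching a stereocentre. The cut is made here because it turns the aza-quaternary centre into an all-carbon one.

**11 ⇒ 9 ⇒ 7 (C–N3; C9–H and C10–H).** The azide comes from the primary alcohol 9. The ring-fusion hydrogen comes from hydrogenation of enone 7 on the face of the arm; the same operation frees the alcohol from its benzyl ether, and C10 is then set by equilibration.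

**7 ⇒ 6 (C9=C10).** Opening ring C at the enone gives the prochiral triketone 6. The forward aldol condensation must choose one of two enantiotopic ring carbonyls. This creates C9a, the one stereocentre that no later step can correct.

**6 ⇒ 4 + 5 and 4 ⇒ 1 + 2 (two C–C bonds at the future C9a).** The unactivated three-carbon arm is attached by reductive alkylation of 1 with aldehyde 2, because a simple 3-halopropyl electrophile would mainly O-alkylate the dione. The activated bromoketone 5 is then used for the enolate alkylation that makes the carbon quaternary.

## Alternatives that were turned down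

**Alternative 1:** *Iridium-catalysed allylic dearomatisation of a pyrrole.*
- **Disconnection:** the C9a–C9 bond, with ring A present as a pyrrole whose C2 is the future C9a.
- **Forward key step:** [Ir(cod)Cl]2, a chiral phosphoramidite and Cs2CO3 ionise an allylic carbonate tethered to the pyrrole. The pyrrole carbon attacks the substituted allyl terminus and gives the vinyl spiro-2H-pyrrole A1 (rings A and C; C11 as a dioxolane; C3 carrying a silyloxymethyl group).
- **For:** the N4–C9a bond exists from the start, so no nitrogen has to be inserted. C9a and C9 are set together under catalyst control, a reaction class with broad precedent. The future C18 is already on C3.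
- **Against:** ring B is missing. The vinyl group supplies only C8 and C7, and N4 becomes a secondary amine wedged between the quaternary C9a and a substituted C3, so its alkylation and a seven-membered ring closure are slow. The 2H-pyrrole must be reduced at C=N and C=C, which sets C3 by hydride with the same facial question as here. Spiro-2H-pyrroles undergo acid-promoted 1,2-shifts that would destroy C9a. The C10 stereocentre must be made beforehand and matched to the catalyst. Ring E still has to be grown from the CH2O group with two new stereocentres.
- **Comparison:** it is stronger on enantiocontrol at C9a, which in the chosen route depends on the least precedented early step. The chosen route offers the complete A/B/C core with carbonyl handles at C5 and C11 after six steps, with two rings closed at once.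

**Alternative 2:** *Three-component coupling on a silyloxycyclopentenone.*
- **Disconnection:** the C10–C15 (ethyl) and C9–C8 bonds on a ring C that is already present.
- **Forward key step:** a lithium ethylzincate (LiZnMe2Et) adds to the enone A3, anti to the silyloxy group. The zinc enolate is alkylated by the propargylic iodide A4, anti to the new ethyl group, and gives the trans,trans cyclopentanone A2.
- **For:** this is the most dependable chemistry of all four routes. The absolute configuration comes from a commercially available enantiopure enone, C9 and C10 are set by substrate control, and the step is convergent.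
- **Against:** no ring is formed. C9a is still a ketone carbon, so N4 and C1–C3 must be added to a ketimine next to C9 with facial control before rings A and B can be closed. The hardest centre is thus left for a long sequence. The C11 oxygen arrives trans to ethyl, whereas the target has it cis, so it must be inverted later. The β-silyloxy ketone can eliminate.
- **Comparison:** it is stronger on reliability and on the source of chirality. The chosen route solves C9a first, as a carbon-only problem, and needs far fewer steps after its key step to reach rings A and B.

**Alternative 3:** *Acyl radical cyclisation onto an alkoxyacrylate.*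
- **Disconnection:** the C11–C12 bond inside ring C.
- **Forward key step:** (Me3Si)3SiH and AIBN turn a phenyl selenoester into the C11 acyl radical. It closes ring C by 5-exo addition to the β-carbon (C12) of a 2-benzyloxyacrylate on C9a and gives ketone A5 (rings A, B, C; lactam carbonyl at C3).
- **For:** C13 with its oxygen and C14 arrive together with ring C, so no separate aldol is needed. Radical conditions tolerate the lactam. A lactam carbonyl at C3 is a direct handle for ring E.
- **Against:** the substrate must already contain the A/B bicycle with the aza-quaternary C9a, the acrylate on it and a branched chain on C9. The central problem is therefore moved into the precursor, not solved. The α-branched acyl radical can lose CO. It has to attack a carbon next to a quaternary centre. The configuration at C12 relative to N4 is not secured.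
- **Comparison:** it is stronger on ring D economy. The chosen route offers a short, carbon-based construction of C9a and leaves the lactam carbonyl at C5, where it activates the only N-α C–H bond (C3) for ring E.

Key step: step 6

**Assumptions.**
- Which pseudoenantiomer of the amine catalyst in step 3 gives (S)-7 cannot be derived from precedent; the one that does is used.
- Compounds 1, 2, 5, 13 (as its toluene solution) and 20 are taken as commercial.

## Steps

**Step 1**
Reactants: 1 cyclohexane-1,3-dione; 2 3-(benzyloxy)propanal
Product: 4 2-[3-(benzyloxy)propyl]cyclohexane-1,3-dione, via alkylidene dione 3 (not isolated)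
Conditions: Hantzsch ester (diethyl 2,6-dimethyl-1,4-dihydropyridine-3,5-dicarboxylate, 1 equiv), L-proline (10 mol%), CH2Cl2, rt
Reagents that add atoms: none
Why: Three-component reductive alkylation: proline-catalysed Knoevenagel condensation gives 3, which the Hantzsch ester reduces by hydride transfer; only carbon is alkylated, whereas an unactivated 3-halopropyl electrophile would mainly O-alkylate this dione, and the fast condensation with the acidic dione should outrun β-elimination of the β-benzyloxy aldehyde.

**Step 2**
Reactants: 4 2-[3-(benzyloxy)propyl]cyclohexane-1,3-dione; 5 1-bromopentan-2-one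
Product: 6 2-[3-(benzyloxy)propyl]-2-(2-oxopentyl)cyclohexane-1,3-dione
Conditions: 1 M aq. NaOH (1.0 equiv), THF, 0 °C to rt
Reagents that add atoms: none
Why: SN2 C-alkylation of the sodium enolate of a 2-alkylcyclohexane-1,3-dione by an α-bromo ketone, a soft and very reactive electrophile; the protic medium hydrogen-bonds the enolate oxygens and favours attack through carbon, and the new quaternary carbon is not yet stereogenic because the two ring carbonyls are equivalent.

**Step 3**
Reactants: 6 2-[3-(benzyloxy)propyl]-2-(2-oxopentyl)cyclohexane-1,3-dione
Product: 7 (S)-3a-[3-(benzyloxy)propyl]-1-ethyl-3,5,6,7-tetrahydro-2H-indene-2,4(3aH)-dione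
Conditions: 9-amino-9-deoxy-epi-quinine or 9-amino-9-deoxy-epi-quinidine (20 mol%, pseudoenantiomer that gives (S)-7), CF3CO2H (40 mol%), toluene, 60 °C
Reagents that add atoms: none
Why: Proposed new method: the primary amine condenses with the side-chain ketone, the enamine formed towards the propyl CH2 adds to one of the two enantiotopic ring carbonyls in a transition state organised by the protonated quinuclidine, and the ketol loses water to the tetrasubstituted enone, which fixes C9a; the closest known reaction type is the amine-catalysed desymmetrising aldol condensation of 2-(3-oxoalkyl)cyclohexane-1,3-diones (Hajos–Parrish–Eder–Sauer–Wiechert reaction), which closes a six-membered enone ring, whereas here a five-membered ring closes in the 5-(enolendo)-exo-trig mode, for which only achiral base- or acid-mediated versions are established.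

**Step 4**
Reactants: 7 (S)-3a-[3-(benzyloxy)propyl]-1-ethyl-3,5,6,7-tetrahydro-2H-indene-2,4(3aH)-dione
Product: 9 (1R,3aS,7aR)-1-ethyl-3a-(3-hydroxypropyl)octahydro-1H-indene-2,4-dione, via all-cis C10 epimer 8 (not isolated)
Conditions: H2 (4 atm), 10% Pd/C, EtOAc–EtOH, rt; filter; K2CO3, MeOH, rt
Reagents that add atoms: none
Why: Heterogeneous hydrogenation should add H2 to the tetrasubstituted enone from the face of the angular arm (the convex face, as with Hajos–Parrish-type enones), giving the cis-fused hydrindane and fixing C9, and it cleaves the benzyl ether by hydrogenolysis; syn addition leaves ethyl cis to C8 in 8, and carbonate in methanol epimerises C10 through the C11 enolate to the more stable isomer with ethyl trans to C8.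

**Step 5**
Reactants: 9 (1R,3aS,7aR)-1-ethyl-3a-(3-hydroxypropyl)octahydro-1H-indene-2,4-dione
Product: 11 (1R,3aS,7aR)-3a-(3-azidopropyl)-1-ethyloctahydro-1H-indene-2,4-dione, via mesylate 10 (not isolated)
Conditions: MsCl, Et3N, CH2Cl2, 0 °C; then NaN3, DMF, 60 °C
Reagents that add atoms: sodium azide [Na+].[N-]=[N+]=[N-]; methanesulfonyl chloride CS(=O)(=O)Cl (its atoms are in 10 only)
Why: Sulfonylation of the primary alcohol (the open form of any hydroxy ketone/hemiketal equilibrium) and SN2 displacement by azide; no stereocentre is touched and C10 already has its thermodynamic configuration.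

**Step 6**
Reactants: 11 (1R,3aS,7aR)-3a-(3-azidopropyl)-1-ethyloctahydro-1H-indene-2,4-dione
Product: 12 tricyclic keto lactam (9R,9aS,10R)
Conditions: CF3SO3H (5 equiv), CH2Cl2, 0 °C to rt
Reagents that add atoms: none
Why: Intramolecular Schmidt reaction: the acid protonates the C5 ketone, the inner azide nitrogen adds to it (6-exo-trig) to give a six-membered azidohydrin, and the C9a–C5 bond shifts from carbon to nitrogen while N2 leaves. The closest known reaction type is the acid-promoted conversion of 2-(3-azidopropyl)cycloalkanones into ring-fused bicyclic lactams. Ring A is closed by this 1,2-shift, which contracts the nitrogen-containing six-membered ring to the pyrrolidine, and ring B arises by one-atom enlargement of the cyclohexanone to the seven-membered lactam. No stereocentre is created: C9a migrates with retention, so the cis relation of the arm and H9 from step 4 becomes the cis B/C fusion, and C10 keeps its thermodynamic configuration even if it enolises in acid. The step needs chemoselectivity between the two ketones: the cyclopentanone carbonyl C11 would require a seven-membered azidohydrin and is left alone. It also needs migration of the quaternary C9a and not of C6H2, which would give a bridged lactam. This is secured by the tether, which places the ring bond C9a–C5 antiperiplanar to the departing N2 when the diazonium group is equatorial, and by the higher migratory aptitude of the more substituted carbon.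

**Step 7**
Reactants: 12 tricyclic keto lactam (9R,9aS,10R); 13 ethyl glyoxylate
Product: 14 aldol adduct ethyl 2-hydroxy-2-(C12-yl)acetate (9R,9aR,10R,12R; C13 either)
Conditions: LDA (LiN(iPr)2, 1.05 equiv), THF, −78 °C; then 13 (freshly distilled), −78 °C; AcOH quench at −78 °C
Reagents that add atoms: none
Why: Lithium enolate aldol addition: LDA should remove a proton from the less substituted α-carbon C12 (CH2) in preference to C10 (CH bearing ethyl) and leaves the less acidic lactam alone, and the enolate should add to the aldehyde from the convex face of ring C, anti to N4 and ring B, placing the side chain cis to C1; the C13 mixture is removed in step 10.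

**Step 8**
Reactants: 14 aldol adduct (9R,9aR,10R,12R; C13 either)
Product: 16 α-hydroxy lactone with ring D closed (9R,9aR,10R,11R,12R; C13 either), via diol ester 15 (not isolated)
Conditions: NaBH4, CeCl3·7H2O, MeOH, −78 to −40 °C; then p-TsOH (cat.), CH2Cl2, rt
Reagents that add atoms: none
Why: Luche reduction: the small hydride should attack the C11 ketone from the face opposite to its two neighbours (ethyl on C10, side chain on C12) and give the all-cis alcohol 15 without retro-aldol or ester reduction at low temperature; acid then closes the γ-lactone by 5-exo-trig acyl substitution, which is possible only for this cis arrangement.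

**Step 9**
Reactants: 16 α-hydroxy lactone (C13 either)
Product: 17 tert-butyldimethylsilyl ether of 16 (C13 either)
Conditions: TBSOTf, 2,6-lutidine, CH2Cl2, 0 °C
Reagents that add atoms: tert-butyldimethylsilyl trifluoromethanesulfonate CC(C)(C)[Si](C)(C)OS(=O)(=O)C(F)(F)F
Why: Silylation of the secondary α-hydroxyl; the ether blocks O-methylation in step 10 and later shields the C12 side of ring A.

**Step 10**
Reactants: 17 silyl ether (C13 either)
Product: 18 C13-methylated silyloxy lactone (9R,9aR,10R,11R,12S,13S)
Conditions: LDA (LiN(iPr)2), THF, −78 °C; then MeI, DMPU, −78 to −40 °C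
Reagents that add atoms: iodomethane CI
Why: Enolate alkylation of an α-silyloxy lactone: both C13 epimers give the same planar enolate, and iodomethane should approach from the exo (convex) face of the cis-fused C/D bicycle, so methyl ends exo (cis to H12) and the silyloxy group endo; the lactam α-protons are less acidic and stay untouched.

**Step 11**
Reactants: 18 C13-methylated silyloxy lactone
Product: 19 3-methoxy lactam (C3 either)
Conditions: graphite anode, Pt cathode, Et4NOTs, MeOH, constant current (about 3 F/mol), 0–10 °C, undivided cell
Reagents that add atoms: methanol CO
Why: Shono oxidation: two-electron anodic oxidation of the amide and loss of a proton give the N-acyliminium ion, which methanol traps; only C3 can react because C9a bears no hydrogen and C5 is the carbonyl, and the C3 mixture is planarised again in step 13.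

**Step 12**
Reactants: 20 3-methylfuran-2(5H)-one
Product: 21 3-methyl-2-(triisopropylsilyloxy)furan
Conditions: TIPSOTf, Et3N, CH2Cl2, 0 °C
Reagents that add atoms: triisopropylsilyl trifluoromethanesulfonate CC(C)[Si](C(C)C)(C(C)C)OS(=O)(=O)C(F)(F)F
Why: O-silylation of the butenolide dienolate gives the aromatic 2-silyloxyfuran, the γ-nucleophile for step 13.

**Step 13**
Reactants: 19 3-methoxy lactam (C3 either); 21 3-methyl-2-(triisopropylsilyloxy)furan
Product: 22 butenolide adduct (3S,9R,9aR,10R,11R,12S,13S,18S)
Conditions: BF3·OEt2, CH2Cl2, −78 °C
Reagents that add atoms: none
Why: Vinylogous Mannich reaction: BF3·OEt2 ionises 19 to the N-acyliminium ion and C5 of the silyloxyfuran adds to C3; attack is expected on the face of ring A syn to C9, because the other face is flanked by C12 with the fully substituted C13 and its endo silyloxy group, and the usual preference of five-membered N-acyliminium ions for the threo adduct should set C18 relative to C3.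

**Step 14**
Reactants: 22 butenolide adduct
Product: 23 saturated lactone E lactam (3S,9R,9aR,10R,11R,12S,13S,18S,20S)
Conditions: H2 (1 atm), 10% Pd/C, EtOAc, rt
Reagents that add atoms: none
Why: Catalytic hydrogenation of the butenolide from the face opposite to the C18 substituent should place the C20 methyl cis to it; lactam, lactone D and silyl ether are inert.

**Step 15**
Reactants: 23 saturated lactone E lactam
Product: 24 C5 thiolactam
Conditions: Lawesson's reagent (0.6 equiv), toluene, 80 °C
Reagents that add atoms: Lawesson's reagent COc1ccc(cc1)P1(=S)SP(=S)(S1)c1ccc(OC)cc1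
Why: Thionation with Lawesson's reagent: the amide carbonyl is far more reactive than the two lactone carbonyls at this temperature, so only C5 should be converted.

**Step 16**
Reactants: 24 C5 thiolactam
Product: 25 silyl ether of the target
Conditions: Raney Ni (W-2), THF–EtOH, rt
Reagents that add atoms: none
Why: Raney nickel desulfurisation reduces the thiocarbonyl to the C5 methylene and leaves lactones, silyl ether and stereocentres untouched; thionation followed by desulfurisation is the standard lactone-tolerant way to deoxygenate a lactam.

**Step 17**
Reactants: 25 silyl ether of the target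
Product: 26 target CNP0260919.3
Conditions: HF·pyridine, THF, 0 °C to rt
Reagents that add atoms: none
Why: Fluoride cleavage of the tertiary silyl ether under non-basic conditions, which should neither open the lactones nor epimerise C20; the amine is only protonated and is freed on work-up.

## Compound list

1 | cyclohexane-1,3-dione | O=C1CCCC(=O)C1 | starting material
2 | 3-(benzyloxy)propanal | O=CCCOCc1ccccc1 | starting material
3 | 2-[3-(benzyloxy)propylidene]cyclohexane-1,3-dione | O=C1CCCC(=O)C1=CCCOCc1ccccc1 | intermediate (not isolated)
4 | 2-[3-(benzyloxy)propyl]cyclohexane-1,3-dione | O=C1CCCC(=O)C1CCCOCc1ccccc1 | intermediate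
5 | 1-bromopentan-2-one | CCCC(=O)CBr | starting material
6 | 2-[3-(benzyloxy)propyl]-2-(2-oxopentyl)cyclohexane-1,3-dione | CCCC(=O)CC1(CCCOCc2ccccc2)C(=O)CCCC1=O | intermediate
7 | (S)-3a-[3-(benzyloxy)propyl]-1-ethyl-3,5,6,7-tetrahydro-2H-indene-2,4(3aH)-dione | CCC1=C2CCCC(=O)[C@@]2(CCCOCc3ccccc3)CC1=O | intermediate
8 | (1S,3aS,7aR)-1-ethyl-3a-(3-hydroxypropyl)octahydro-1H-indene-2,4-dione (cis-fused, ethyl cis to C8) | CC[C@@H]1C(=O)C[C@]2(CCCO)C(=O)CCC[C@H]12 | intermediate (not isolated)
9 | (1R,3aS,7aR)-1-ethyl-3a-(3-hydroxypropyl)octahydro-1H-indene-2,4-dione (cis-fused, ethyl trans to C8) | CC[C@H]1C(=O)C[C@]2(CCCO)C(=O)CCC[C@H]12 | intermediate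
10 | 3-[(1R,3aS,7aR)-1-ethyl-2,4-dioxooctahydro-3aH-inden-3a-yl]propyl methanesulfonate | CC[C@H]1C(=O)C[C@]2(CCCOS(C)(=O)=O)C(=O)CCC[C@H]12 | intermediate (not isolated)
11 | (1R,3aS,7aR)-3a-(3-azidopropyl)-1-ethyloctahydro-1H-indene-2,4-dione | CC[C@H]1C(=O)C[C@]2(CCCN=[N+]=[N-])C(=O)CCC[C@H]12 | intermediate
12 | tricyclic keto lactam, rings A, B and C; lactam carbonyl at C5, ketone at C11, ethyl on C10 trans to C8, B/C cis-fused (9R,9aS,10R) | CC[C@H]1C(=O)C[C@]23CCCN2C(=O)CCC[C@H]13 | intermediate
13 | ethyl glyoxylate | CCOC(=O)C=O | starting material
14 | aldol adduct: 12 with CH(OH)CO2Et on C12, cis to C1 and trans to N4 (9R,9aR,10R,12R; C13 either) | CC[C@H]1C(=O)[C@@H](C(O)C(=O)OCC)[C@]23CCCN2C(=O)CCC[C@H]13 | intermediate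
15 | diol ester: C11 hydroxyl cis to the C10 ethyl and to the C12 side chain (9R,9aR,10R,11R,12S; C13 either) | CC[C@H]1[C@@H](O)[C@@H](C(O)C(=O)OCC)[C@]23CCCN2C(=O)CCC[C@H]13 | intermediate (not isolated)
16 | α-hydroxy lactone, ring D cis-fused to ring C (9R,9aR,10R,11R,12R; C13 either) | CC[C@H]1[C@H]2OC(=O)C(O)[C@H]2[C@]23CCCN2C(=O)CCC[C@H]13 | intermediate
17 | tert-butyldimethylsilyl ether of 16 (9R,9aR,10R,11R,12S; C13 either) | CC[C@H]1[C@H]2OC(=O)C(O[Si](C)(C)C(C)(C)C)[C@H]2[C@]23CCCN2C(=O)CCC[C@H]13 | intermediate
18 | C13-methylated silyloxy lactone, methyl exo and silyloxy endo (9R,9aR,10R,11R,12S,13S) | CC[C@H]1[C@H]2OC(=O)[C@@](C)(O[Si](C)(C)C(C)(C)C)[C@H]2[C@]23CCCN2C(=O)CCC[C@H]13 | intermediate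
19 | 3-methoxy derivative of 18 (C3 either) | CC[C@H]1[C@H]2OC(=O)[C@@](C)(O[Si](C)(C)C(C)(C)C)[C@H]2[C@]23CCC(OC)N2C(=O)CCC[C@H]13 | intermediate
20 | 3-methylfuran-2(5H)-one | CC1=CCOC1=O | starting material
21 | 3-methyl-2-(triisopropylsilyloxy)furan | Cc1ccoc1O[Si](C(C)C)(C(C)C)C(C)C | intermediate
22 | butenolide adduct: 4-methyl-5-oxo-2,5-dihydrofuran-2-yl on C3, cis to C9, threo (3S,9R,9aR,10R,11R,12S,13S,18S) | CC[C@H]1[C@H]2OC(=O)[C@@](C)(O[Si](C)(C)C(C)(C)C)[C@H]2[C@]23CC[C@@H]([C@@H]4C=C(C)C(=O)O4)N2C(=O)CCC[C@H]13 | intermediate
23 | saturated lactone E lactam, C20 methyl cis to the C18 substituent (3S,9R,9aR,10R,11R,12S,13S,18S,20S) | CC[C@H]1[C@H]2OC(=O)[C@@](C)(O[Si](C)(C)C(C)(C)C)[C@H]2[C@]23CC[C@@H]([C@@H]4C[C@H](C)C(=O)O4)N2C(=O)CCC[C@H]13 | intermediate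
24 | C5 thiolactam of 23 | CC[C@H]1[C@H]2OC(=O)[C@@](C)(O[Si](C)(C)C(C)(C)C)[C@H]2[C@]23CC[C@@H]([C@@H]4C[C@H](C)C(=O)O4)N2C(=S)CCC[C@H]13 | intermediate
25 | tert-butyldimethylsilyl ether of the target (3S,9R,9aR,10R,11R,12S,13S,18S,20S) | CC[C@H]1[C@H]2OC(=O)[C@@](C)(O[Si](C)(C)C(C)(C)C)[C@H]2[C@]23CC[C@@H]([C@@H]4C[C@H](C)C(=O)O4)N2CCCC[C@H]13 | intermediate
26 | CNP0260919.3 (3S,9R,9aR,10R,11R,12S,13S,18S,20S) | CC[C@H]1[C@H]2OC(=O)[C@@](C)(O)[C@H]2[C@]23CC[C@@H]([C@@H]4C[C@H](C)C(=O)O4)N2CCCC[C@H]13 | target

## Step count and least certain steps

Total: 17 steps. Longest linear sequence: 16 steps (steps 1–11 and 13–17); step 12 is a one-step side branch.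

**Step 3 (Proposed new method).**
- **What may go wrong:** the enamine cyclisation may be slow or poorly enantioselective, because the five-membered enolendo closure strains the enamine transition state. Reversible formation of a bridged ketol through a ring-ketone enamine, or ring opening of the 2,2-disubstituted dione, may compete.
- **Fallback (known chemistry), from 6 back to 7:** the standard base-mediated aldol condensation of a 1,4-diketone to a cyclopentenone (catalytic KOtBu in tBuOH, or KOH in MeOH) gives racemic enone. The enantiomers are separated by preparative chromatography on a chiral stationary phase. (S)-7 is taken on and the (R)-enone F1 is discarded. This replaces catalytic desymmetrisation by resolution, at the cost of half the material at an early stage.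

**Step 6 (key step).**
- **What may go wrong:** C6H2 may migrate in place of C9a if the diazonium group reacts from an axial position, giving a bridged lactam. The azidohydrin may fragment at the quaternary carbon. The 1,4-diketone may self-condense in strong acid.
- **Fallback, from 11 back to 12:** triphenylphosphane in hot toluene (Staudinger reduction and intramolecular aza-Wittig reaction with the C5 ketone) gives the tricyclic imine F2. mCPBA oxidises it to the ring-fused oxaziridine F3. Irradiation at 254 nm rearranges the oxaziridine to the lactam. In F3 the ring fusion forces C9a to lie trans to the nitrogen lone pair, so the stereoelectronic rule of this photorearrangement moves C9a to nitrogen and gives 12. The regiochemistry is then fixed by geometry and not by a conformational preference.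

**Step 2.**
- **What may go wrong:** competing O-alkylation of the dione enolate, and base-induced self-condensation of the bromoketone.
- **Fallback, from 4 back to 6:** C-alkylation with 1-bromopent-2-yne in aqueous NaOH (propargylic halides alkylate 2-alkyl-1,3-diones on carbon) gives the alkynyl dione F4. Hydration with Ph3PAuCl/AgOTf in aqueous dioxane (or HgSO4/H2SO4) gives triketone 6. A ring carbonyl adds to the proximal alkyne carbon in 5-exo-dig fashion, which places the new ketone at C11.

**Step 7.**
- **What may go wrong:** partial enolisation on the ethyl-bearing side (C10), and proton transfer or retro-aldol in the lithium aldolate, which would erode the regiochemistry and the C12 configuration.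
- **Fallback, from 12 back to 14:** deprotonation with LDA in the presence of Me3SiCl (internal quench) gives the kinetic silyl enol ether F5, whose regiochemistry can be checked and purified. A Mukaiyama aldol addition to 13 (TiCl4, CH2Cl2, −78 °C) then gives 14 under Lewis-acidic conditions, where the adduct cannot revert or equilibrate.

**Step 13.**
- **What may go wrong:** the silyloxyfuran may attack the face of the N-acyliminium ion syn to C12, because the steric difference between the two faces of ring A is modest. The threo preference may be low. The ion may lose a proton to the enamide.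
- **Fallback, from 18 back to 23:** the order in which carbon and hydrogen arrive at C3 is reversed, so that the face preferred by an incoming reagent is taken by hydride and the carbon substituent ends on the other face.
  1. RuCl3 (cat.)/NaIO4 oxidises C3 to the imide F6.
  2. Vinylmagnesium bromide with CeCl3 adds to the five-membered imide carbonyl, expected to be the more electrophilic one, giving the vinyl carbinol lactam F7.
  3. Et3SiH/BF3·OEt2 reduces the derived N-acyliminium ion to the 3-vinyl lactam F8.
  4. Ozonolysis with Me2S work-up gives the aldehyde F9.
  5. Zinc and ethyl 2-(bromomethyl)acrylate add to the aldehyde and the product lactonises to the α-methylene lactone F10. C18 is set under chelate or Felkin–Anh control, which has to be established.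
  6. Hydrogenation over Pd/C from the face opposite to the C18 substituent gives 23.

## Further compounds

F1 | step 3 | (R)-3a-[3-(benzyloxy)propyl]-1-ethyl-3,5,6,7-tetrahydro-2H-indene-2,4(3aH)-dione | CCC1=C2CCCC(=O)[C@]2(CCCOCc3ccccc3)CC1=O
F2 | step 6 | tricyclic imine from aza-Wittig closure of the arm nitrogen onto C5 (9R,9aS,10R) | CC[C@H]1C(=O)C[C@]23CCCN=C2CCC[C@H]13
F3 | step 6 | ring-fused oxaziridine of F2 (N–O–C5 ring, cis-fused; either face) | CC[C@H]1C(=O)C[C@]23CCCN4OC24CCC[C@H]13
F4 | step 2 | 2-[3-(benzyloxy)propyl]-2-(pent-2-yn-1-yl)cyclohexane-1,3-dione | CCC#CCC1(CCCOCc2ccccc2)C(=O)CCCC1=O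
F5 | step 7 | trimethylsilyl enol ether of 12 (C11–O–Si, C11=C12) | CC[C@H]1C(O[Si](C)(C)C)=C[C@]23CCCN2C(=O)CCC[C@H]13
F6 | step 13 | imide: 18 with a carbonyl at C3 | CC[C@H]1[C@H]2OC(=O)[C@@](C)(O[Si](C)(C)C(C)(C)C)[C@H]2[C@]23CCC(=O)N2C(=O)CCC[C@H]13
F7 | step 13 | 3-hydroxy-3-vinyl lactam (C3 either) | CC[C@H]1[C@H]2OC(=O)[C@@](C)(O[Si](C)(C)C(C)(C)C)[C@H]2[C@]23CCC(O)(C=C)N2C(=O)CCC[C@H]13
F8 | step 13 | 3-vinyl lactam, vinyl cis to C9 | CC[C@H]1[C@H]2OC(=O)[C@@](C)(O[Si](C)(C)C(C)(C)C)[C@H]2[C@]23CC[C@@H](C=C)N2C(=O)CCC[C@H]13
F9 | step 13 | 3-formyl lactam | CC[C@H]1[C@H]2OC(=O)[C@@](C)(O[Si](C)(C)C(C)(C)C)[C@H]2[C@]23CC[C@@H](C=O)N2C(=O)CCC[C@H]13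
F10 | step 13 | α-methylene lactone E lactam (18S) | CC[C@H]1[C@H]2OC(=O)[C@@](C)(O[Si](C)(C)C(C)(C)C)[C@H]2[C@]23CC[C@@H]([C@@H]4CC(=C)C(=O)O4)N2C(=O)CCC[C@H]13
A1 | alternative 1 | vinyl-substituted spiro-2H-pyrrole (rings A and C, C11 dioxolane, silyloxymethyl on C3) | CC[C@H]1C2(OCCO2)C[C@@]3(C=CC(CO[Si](C)(C)C(C)(C)C)=N3)[C@@H]1C=C
A2 | alternative 2 | (2R,3R,4R)-4-(tert-butyldimethylsilyloxy)-2-[4-(tert-butyldimethylsilyloxy)but-2-yn-1-yl]-3-ethylcyclopentan-1-one | CC[C@H]1[C@H](O[Si](C)(C)C(C)(C)C)CC(=O)[C@@H]1CC#CCO[Si](C)(C)C(C)(C)C
A3 | alternative 2 | (R)-4-(tert-butyldimethylsilyloxy)cyclopent-2-en-1-one | O=C1C=C[C@H](O[Si](C)(C)C(C)(C)C)C1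
A4 | alternative 2 | tert-butyl[(4-iodobut-2-yn-1-yl)oxy]dimethylsilane | ICC#CCO[Si](C)(C)C(C)(C)C
A5 | alternative 3 | ring C ketone with a benzyloxy ester side chain on C12 and the lactam carbonyl at C3 (either epimer at the benzyloxy carbon) | CC[C@H]1C(=O)[C@@H](C(OCc2ccccc2)C(=O)OC)[C@]23CCC(=O)N2CCCC[C@H]13
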